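Sunday's run reads 0% starting material at 8.00 h, yet over-reacted product still climbs from 48% to 53% by 12.0 h. So we follow that late creep.

| setting | Sunday's | Monday's | midnight | spring |
|---|---|---|---|---|
| starting material | 0.050 M | 0.075 M | 0.10 M | 0.10 M |
| gas phase | 16 mM (held) | 16 mM (held) | 16 mM (held) | 16 mM (held) |
| remark | run made earlier | run made earlier |  |  |
| time |  |  | 10 h | 20 h |

| run | time / h | isomer of the product / % | target / % | starting material / % | over-reacted product / % |
|---|---|---|---|---|---|
| Sunday's | 1.50 | 9 | 24 | 55 | 10 |
| Sunday's | 4.00 | 37 | 18 | 13 | 30 |
| Sunday's | 8.00 | 48 | 4 | 0 | 48 |
| Sunday's | 12.0 | 40 | 2 | 1 | 53 |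
| Monday's | 3.00 | 27 | 23 | 36 | 15 |
| Monday's | 6.00 | 49 | 11 | 5 | 33 |
| Monday's | 10.0 | 49 | 3 | 1 | 47 |
| Monday's | 12.0 | 51 | 3 | 3 | 51 |

(scatter of a reading: 1.5 percentage points)

- at the start none of the gas phase is in solution

* which of these there is most of at the end, counted by the starting material in it, midnight (over-reacted product / starting material / target / isomer of the product)
* which of these there is most of at the end, counted by the starting material in it, spring (over-reacted product / starting material / target / isomer of the product)
* amount of the one of these that there is most of at the end, in percent of the starting material charged, midnight
* amount of the one of these that there is most of at the end, in percent of the starting material charged, spring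

Call the rest the share of the charge not yet over-reacted product. From those two Sunday readings we get 27.4 h for the rest half-life, the time in which that share halves after starting material reads 0%; it is a reading, with wide scatter.

But does it apply at 0.10 M? Monday's run is down to 5% starting material at 6.00 h. Scaled by charge, that point falls at 8.00 h, earlier than the 10 h of midnight, so we use it for both flasks.

At 12.0 h the rest reads 47.0% on Sunday and 49.0% on Monday. The charges step evenly, so we extend this to 51.0% at 0.10 M. Our reckoning then runs back to 53.6% for midnight and forward to 41.7% for spring.

Taking off the 2% target that Sunday's run read at 12.0 h, as a stand-in for midnight's target, we expect midnight to show isomer of the product at 51.6%. In spring we expect over-reacted product to lead at 58.3%, more than the rest.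

The forecast gives isomer of the product at 52% for midnight and isomer of the product at 53% for spring: “though the margin is small”. We part from it on spring.

The flask gives isomer of the product at 52.4% for midnight and over-reacted product at 55.6% for spring.

    gas phase ⇌ dissolved gas, rate k1*(csat - [dissolved gas]) (kL = 0.0380 min⁻¹)
    starting material + dissolved gas → target (k = 0.970 M⁻¹ min⁻¹)
    dissolved gas + target → over-reacted product (k = 0.710 M⁻¹ min⁻¹)
    target ⇌ isomer of the product (K = 13.0, k = 0.00820 min⁻¹)

In spring, target and isomer of the product relax by their own step alone with a half-life of 1.31 h, shorter than the rest half-life of 30.1 h reckoned from spring's change between 10 h and 20 h, and isomer of the product, the resting state of that pair, holds 42.9% against 1.43% target at 20 h. Starting from the 47.2% over-reacted product of the spring flask stopped at 12 h, our 27.4 h gives 99.5% at 200 h, and spring left that long holds 99.1%.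

The data were generated by integration for an exercise; scatter was added.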